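(All runs come from a simulation with made-up constants, and the scatter is random.)

The left-handed product stood at 15.6% after 2.00 min in the teal flask, and at 9.8% after 2.00 min in the green flask, which had less catalyst than teal.

| setting | teal | green | flask |
|---|---|---|---|
| left-handed substrate | 0.80 M | 0.80 M | 0.80 M |
| right-handed substrate | 0.80 M | 0.80 M | 0.80 M |
| solid reagent | 0.60 equiv | 0.60 equiv | 0.600 equiv |
| free catalyst | 0.082 mol% | 0.055 mol% | 0.082 mol% |
| impurity | 0.38 mM | 0.38 mM | 0.38 mM |
| remark | the very flask that is asked about, followed so far | run made earlier |  |

| teal: time / min | teal: left-handed product / % | green: time / min | green: left-handed product / % |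
|---|---|---|---|
| 1.00 | 7.4 | 2.00 | 9.8 |
| 2.00 | 15.6 | 4.00 | 18.9 |
| 3.00 | 20.6 | 6.00 | 18.8 |
| 4.00 | 21.8 | 8.00 | 21.3 |
| 5.00 | 21.0 | 10.0 | 21.9 |
| 6.00 | 20.9 | 12.0 | 24.0 |

(standard deviation of a reading: 1 percentage point)

- free catalyst is single-handed; left-handed substrate and right-handed substrate are mirror images of each other, charged as a racemate, each of them at the stated concentration
- solid, in amounts per volume of the solution: solid reagent
- steps that have been proposed: coupling partner + free catalyst + left-handed substrate -> free catalyst + left-handed product; coupling partner + free catalyst + right-handed substrate -> free catalyst + right-handed product; solid reagent <-> coupling partner; free catalyst + impurity -> spent catalyst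
- at the start none of the solid reagent is in solution

1. apparent order in free catalyst when 5.0% of the left-handed substrate and right-handed substrate together are converted (percent change of the rate of making left-handed product for one percent more free catalyst charged)
2. factor on the rate of making left-handed product when 5.0% of the left-handed substrate and right-handed substrate together are converted if free catalyst is charged twice over

I reckoned with the working catalyst, the catalyst charged less the impurity, taken one for one and early: 0.276 mM in the teal flask, 0.0600 mM in the green flask. From above, if the rate followed working catalyst, charging twice over would give 0.932 mM, so a factor of 3.38 and an order of 2.38. From below, if dissolving of the solid reagent were the rate-limiting step, the factor would be 1 and the order 0. The readings tightened this: the ratio of the two readings I began with, taken as a ratio of rates, was 1.59, less than the 4.60 in working catalyst, so I let the rate level off as c/(c + K), with c the working catalyst. That gave a reading of K = 0.0543 mM, carrying the scatter, and so I committed to a factor of 1.13 and an order of 0.391.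

The forecast gave an order of 1 and a factor of 1.95, "with dissolution capping the high side", inside my wide bracket but above my tightened factor. The flask gives an order of 0.33 and a factor of 1.09.

    coupling partner + free catalyst + left-handed substrate → free catalyst + left-handed product (k = 351 M⁻² s⁻¹)
    coupling partner + free catalyst + right-handed substrate → free catalyst + right-handed product (k = 129 M⁻² s⁻¹)
    solid reagent ⇌ coupling partner, rate k3*(cs3 - [coupling partner]) while solid is left; crystals form when [coupling partner] > cs3 (solubility = 0.450 M, k = 0.00709 s⁻¹)
    free catalyst + impurity → spent catalyst (k = 883 M⁻¹ s⁻¹)

At the charged substrate, the 0.276 mM of working catalyst in the teal flask takes up dissolved coupling partner, by the two coupling steps together, with a rate constant of 0.106 s⁻¹, which is 15.0 times the 0.00709 s⁻¹ of dissolving. In the green flask, the 0.0600 mM of working catalyst gives 0.0230 s⁻¹, still 3.24 times the dissolving.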